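**Retrosynthetic overview**

- Target: (3S,6E)-1-(3,4-dihydroxyphenyl)-7-(4-hydroxyphenyl)hept-6-en-3-yl acetate, chain numbered C1 (benzylic to catechol ring A) to C7 (styrenic carbon on ring B). The strategy rests on one feature: ring B carries its only OH on C4', exactly para to C1' (the ring carbon bonded to C7), so ring B is the two-electron reduction product of a p-quinol whose carbinol carbon is C1'.
- Key disconnection C7–C1': an (E)-alkenyllithium from the C7 vinyl iodide adds to the carbonyl of 4,4-dimethoxycyclohexa-2,5-dienone. Afterwards: ketal hydrolysis, C3 acetylation at the quinol stage (where the only other OH is tertiary), Zn/AcOH aromatisation, fluoride release of the ring A catechol.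
- Vinyl iodide: hydrozirconation–iodination of the C6≡C7 alkyne. The C1–C7 chain and the C3 stereocentre come from (R)-epichlorohydrin, opened at C2 by the ring A benzylic Grignard reagent and, after epoxide re-closure, at C4 by allenylmagnesium bromide.
- Ring order: ring A is purchased (3,4-dihydroxybenzaldehyde); ring B enters as a preformed six-membered dienone ketal and is the last ring to become aromatic; no ring is made by cyclisation.

Key step: step 10

Conventions: TBS = tert-butyldimethylsilyl, TBSO = tert-butyldimethylsilyloxy, TES = triethylsilyl; C1'–C6' are the ring B carbons. The CIP descriptor at C3 changes from R (compounds 7, 8) to S (compound 11 onwards) by priority rules only; no bond at that carbon is broken.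

**Step 1**
Reactants: 1 3,4-dihydroxybenzaldehyde
Product: 2 3,4-bis(TBSO)benzaldehyde
Conditions: TBSCl (2.4 equiv), imidazole (5 equiv), DMF, rt
Reagents that add atoms: tert-butyldimethylsilyl chloride, CC(C)(C)[Si](C)(C)Cl
Why: Imidazole-promoted O-silylation of both phenols gives aryl silyl ethers that tolerate the Grignard, organolithium and zinc steps and can be removed by fluoride at the end.

**Step 2**
Reactants: 2 3,4-bis(TBSO)benzaldehyde
Product: 3 [3,4-bis(TBSO)phenyl]methanol
Conditions: NaBH4, THF/MeOH (10:1), 0 °C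
Reagents that add atoms: none
Why: Borohydride reduction of the aryl aldehyde is fast at 0 °C, and short exposure in mostly THF should leave the aryl silyl ethers intact.

**Step 3**
Reactants: 3 [3,4-bis(TBSO)phenyl]methanol
Product: 4 4-(chloromethyl)-1,2-bis(TBSO)benzene
Conditions: PPh3, CCl4, CH2Cl2, 0 °C → rt
Reagents that add atoms: carbon tetrachloride, ClC(Cl)(Cl)Cl
Why: The Appel chlorination converts the activated benzylic alcohol under neutral conditions, so no acid is present that could cleave the silyl ethers.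

**Step 4**
Reactants: 4 4-(chloromethyl)-1,2-bis(TBSO)benzene; 5 (R)-epichlorohydrin
Product: 7 (2R)-1-chloro-4-[3,4-bis(TBSO)phenyl]butan-2-ol, via benzylic Grignard reagent 6 (not isolated)
Conditions: Mg turnings, THF, 0 °C (slow addition of 4); then CuI (10 mol %), 5, THF, −40 → −20 °C; aq. NH4Cl
Reagents that add atoms: none
Why: Copper-catalysed Grignard opening of the epoxide at its unsubstituted carbon (SN2) forms the C1–C2 bond without touching the stereogenic carbon, so the C3 configuration is taken directly from (R)-epichlorohydrin, and the chloride is not displaced at low temperature.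

**Step 5**
Reactants: 7 (2R)-1-chloro-4-[3,4-bis(TBSO)phenyl]butan-2-ol
Product: 8 (2R)-2-{2-[3,4-bis(TBSO)phenyl]ethyl}oxirane
Conditions: NaH, THF, 0 °C → rt
Reagents that add atoms: none
Why: Intramolecular Williamson etherification (3-exo-tet) of the alkoxide onto CH2Cl closes the epoxide with retention at the stereocentre, whose C–O bond is not broken, and NaH avoids the methanolic bases that cleave aryl silyl ethers.

**Step 6**
Reactants: 8 (2R)-2-{2-[3,4-bis(TBSO)phenyl]ethyl}oxirane; 9 propargyl bromide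
Product: 11 (3S)-1-[3,4-bis(TBSO)phenyl]hept-6-yn-3-ol, via allenylmagnesium bromide 10 (not isolated)
Conditions: Mg, HgCl2 (1 mol %), Et2O, 0 °C; then 8, Et2O, −78 → 0 °C; aq. NH4Cl
Reagents that add atoms: none
Why: Allenylmagnesium bromide attacks the terminal epoxide carbon through its γ-carbon (SE2' propargylation) to give the homopropargylic alcohol and the C4–C5 bond, again leaving the stereocentre untouched.

**Step 7**
Reactants: 11 (3S)-1-[3,4-bis(TBSO)phenyl]hept-6-yn-3-ol
Product: 12 {[(3S)-1-[3,4-bis(TBSO)phenyl]hept-6-yn-3-yl]oxy}triethylsilane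
Conditions: TESCl, imidazole, DMAP (cat.), CH2Cl2, 0 °C → rt
Reagents that add atoms: chlorotriethylsilane, CC[Si](Cl)(CC)CC
Why: Silylation of the secondary alcohol gives a TES ether that withstands Cp2Zr(H)Cl and t-BuLi yet is cleaved later by dilute acid that spares aryl TBS ethers.

**Step 8**
Reactants: 12 {[(3S)-1-[3,4-bis(TBSO)phenyl]hept-6-yn-3-yl]oxy}triethylsilane
Product: 14 {[(3S,6E)-1-[3,4-bis(TBSO)phenyl]-7-iodohept-6-en-3-yl]oxy}triethylsilane, via alkenylzirconocene chloride 13 (not isolated)
Conditions: Cp2Zr(H)Cl (1.3 equiv), THF, rt, dark; then I2, THF, 0 °C; aq. Na2S2O3/NaHCO3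
Reagents that add atoms: iodine, II
Why: Schwartz hydrozirconation adds Zr–H syn across the terminal alkyne with zirconium on C7, and iodinolysis of the C–Zr bond with retention gives the E vinyl iodide only.

**Step 9**
Reactants: 15 4-methoxyphenol
Product: 16 4,4-dimethoxycyclohexa-2,5-dien-1-one
Conditions: PhI(OAc)2 (1.1 equiv), MeOH, 0 °C → rt
Reagents that add atoms: methanol, CO
Why: Oxidative dearomatisation of a p-alkoxyphenol with PhI(OAc)2 generates a cation that methanol traps at the para carbon, the standard preparation of this quinone monoketal.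

**Step 10**
Reactants: 14 {[(3S,6E)-1-[3,4-bis(TBSO)phenyl]-7-iodohept-6-en-3-yl]oxy}triethylsilane; 16 4,4-dimethoxycyclohexa-2,5-dien-1-one
Product: 18 1-[(1E,5S)-7-[3,4-bis(TBSO)phenyl]-5-(triethylsilyloxy)hept-1-en-1-yl]-4,4-dimethoxycyclohexa-2,5-dien-1-ol, via alkenyllithium 17 (not isolated)
Conditions: t-BuLi (2.0 equiv), Et2O, −78 °C; then 16 (1.2 equiv) in THF, −78 → −40 °C; H2O; chromatography on Et3N-washed SiO2
Reagents that add atoms: none
Why: Two equivalents of t-BuLi effect iodine–lithium exchange on 14 (the second destroys the t-BuI formed), and the resulting (E)-alkenyllithium 17, configurationally stable at −78 °C, attacks the only carbonyl of 16 to form the C7–C1' bond and a tertiary bis-allylic lithium alkoxide. The closest known reaction type is the 1,2-addition of aryl-, alkenyl- and alkynyllithium reagents to quinone monoketals, the standard entry to p-quinol ketals. No ring is closed: ring B arrives intact as a cyclohexa-2,5-diene and is aromatised in step 13. No stereocentre is created, because the new carbinol carbon carries two identical ring arms. The step needs 1,2- rather than 1,4-addition and addition rather than proton or electron transfer; the hard, unhindered lithium nucleophile, the absence of enolisable hydrogens in 16, the ketal masking the second quinone carbonyl and the low temperature should secure this. The E geometry of the target was fixed in step 8 and is only carried through here.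

**Step 11**
Reactants: 18 1-[(1E,5S)-7-[3,4-bis(TBSO)phenyl]-5-(triethylsilyloxy)hept-1-en-1-yl]-4,4-dimethoxycyclohexa-2,5-dien-1-ol
Product: 20 4-hydroxy-4-[(1E,5S)-7-[3,4-bis(TBSO)phenyl]-5-hydroxyhept-1-en-1-yl]cyclohexa-2,5-dien-1-one, via TES-protected quinol 19 (not isolated)
Conditions: 1 M aq. HCl/THF (1:4), 0 °C → rt
Reagents that add atoms: water, O
Why: Acid-catalysed acetal hydrolysis is very fast here because it passes through a methoxy-stabilised cyclohexadienyl cation, and the same dilute acid then hydrolyses the secondary TES ether while the aryl TBS ethers and the electron-poor quinol, whose carbinol cannot ionise easily, should persist.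

**Step 12**
Reactants: 20 4-hydroxy-4-[(1E,5S)-7-[3,4-bis(TBSO)phenyl]-5-hydroxyhept-1-en-1-yl]cyclohexa-2,5-dien-1-one
Product: 21 (3S,6E)-1-[3,4-bis(TBSO)phenyl]-7-(1-hydroxy-4-oxocyclohexa-2,5-dien-1-yl)hept-6-en-3-yl acetate
Conditions: Ac2O, pyridine, 0 °C → rt (no DMAP)
Reagents that add atoms: acetic anhydride, CC(=O)OC(C)=O
Why: Pyridine-mediated acetylation reaches only the secondary C3 alcohol, since the tertiary quinol hydroxyl is too hindered without DMAP and no phenol is free at this stage (any over-acetylated quinol would converge to the same product in step 13).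

**Step 13**
Reactants: 21 (3S,6E)-1-[3,4-bis(TBSO)phenyl]-7-(1-hydroxy-4-oxocyclohexa-2,5-dien-1-yl)hept-6-en-3-yl acetate
Product: 22 (3S,6E)-1-[3,4-bis(TBSO)phenyl]-7-(4-hydroxyphenyl)hept-6-en-3-yl acetate
Conditions: Zn dust, AcOH/THF, rt
Reagents that add atoms: none
Why: Reductive aromatisation of a p-quinol: zinc transfers two electrons to the dienone, the dienolate expels the hydroxyl at the γ-carbon C1' (a vinylogous α-ketol reduction), and the gain of aromaticity drives formation of the 4-alkenylphenol without affecting the acetate, the alkene or the silyl ethers.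

**Step 14**
Reactants: 22 (3S,6E)-1-[3,4-bis(TBSO)phenyl]-7-(4-hydroxyphenyl)hept-6-en-3-yl acetate
Product: 23 (3S,6E)-1-(3,4-dihydroxyphenyl)-7-(4-hydroxyphenyl)hept-6-en-3-yl acetate
Conditions: KHF2 (excess), MeOH, rt, under argon
Reagents that add atoms: none
Why: Bifluoride desilylation is selective for phenolic silyl ethers and runs under weakly acidic conditions, which should keep the alkyl acetate in place and suppress air oxidation of the liberated catechol.

**Compound list**

1 | 3,4-dihydroxybenzaldehyde | O=Cc1ccc(O)c(O)c1 | starting material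
2 | 3,4-bis(tert-butyldimethylsilyloxy)benzaldehyde | O=Cc1ccc(O[Si](C)(C)C(C)(C)C)c(O[Si](C)(C)C(C)(C)C)c1 | intermediate
3 | [3,4-bis(tert-butyldimethylsilyloxy)phenyl]methanol | OCc1ccc(O[Si](C)(C)C(C)(C)C)c(O[Si](C)(C)C(C)(C)C)c1 | intermediate
4 | 4-(chloromethyl)-1,2-bis(tert-butyldimethylsilyloxy)benzene | ClCc1ccc(O[Si](C)(C)C(C)(C)C)c(O[Si](C)(C)C(C)(C)C)c1 | intermediate
5 | (R)-epichlorohydrin | ClC[C@H]1CO1 | starting material
6 | [3,4-bis(tert-butyldimethylsilyloxy)benzyl]magnesium chloride | Cl[Mg]Cc1ccc(O[Si](C)(C)C(C)(C)C)c(O[Si](C)(C)C(C)(C)C)c1 | intermediate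
7 | (2R)-1-chloro-4-[3,4-bis(tert-butyldimethylsilyloxy)phenyl]butan-2-ol | ClC[C@H](O)CCc1ccc(O[Si](C)(C)C(C)(C)C)c(O[Si](C)(C)C(C)(C)C)c1 | intermediate
8 | (2R)-2-{2-[3,4-bis(tert-butyldimethylsilyloxy)phenyl]ethyl}oxirane | C1O[C@@H]1CCc2ccc(O[Si](C)(C)C(C)(C)C)c(O[Si](C)(C)C(C)(C)C)c2 | intermediate
9 | propargyl bromide | BrCC#C | starting material
10 | allenylmagnesium bromide | C=C=C[Mg]Br | intermediate
11 | (3S)-1-[3,4-bis(tert-butyldimethylsilyloxy)phenyl]hept-6-yn-3-ol | C#CCC[C@H](O)CCc1ccc(O[Si](C)(C)C(C)(C)C)c(O[Si](C)(C)C(C)(C)C)c1 | intermediate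
12 | {[(3S)-1-[3,4-bis(tert-butyldimethylsilyloxy)phenyl]hept-6-yn-3-yl]oxy}triethylsilane | C#CCC[C@H](O[Si](CC)(CC)CC)CCc1ccc(O[Si](C)(C)C(C)(C)C)c(O[Si](C)(C)C(C)(C)C)c1 | intermediate
13 | (E)-alkenylzirconocene chloride: Cp2Zr(Cl) bonded to C7 of the chain of 12 after syn Zr–H addition (Cp rings drawn σ-bonded) | Cl[Zr](C1C=CC=C1)(C1C=CC=C1)/C=C/CC[C@H](O[Si](CC)(CC)CC)CCc1ccc(O[Si](C)(C)C(C)(C)C)c(O[Si](C)(C)C(C)(C)C)c1 | intermediate
14 | {[(3S,6E)-1-[3,4-bis(tert-butyldimethylsilyloxy)phenyl]-7-iodohept-6-en-3-yl]oxy}triethylsilane | I/C=C/CC[C@H](O[Si](CC)(CC)CC)CCc1ccc(O[Si](C)(C)C(C)(C)C)c(O[Si](C)(C)C(C)(C)C)c1 | intermediate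
15 | 4-methoxyphenol | COc1ccc(O)cc1 | starting material
16 | 4,4-dimethoxycyclohexa-2,5-dien-1-one | COC1(OC)C=CC(=O)C=C1 | intermediate
17 | (E)-alkenyllithium: the C7–Li analogue of 14 | [Li]/C=C/CC[C@H](O[Si](CC)(CC)CC)CCc1ccc(O[Si](C)(C)C(C)(C)C)c(O[Si](C)(C)C(C)(C)C)c1 | intermediate
18 | 1-[(1E,5S)-7-[3,4-bis(tert-butyldimethylsilyloxy)phenyl]-5-(triethylsilyloxy)hept-1-en-1-yl]-4,4-dimethoxycyclohexa-2,5-dien-1-ol | COC1(OC)C=CC(O)(/C=C/CC[C@H](O[Si](CC)(CC)CC)CCc2ccc(O[Si](C)(C)C(C)(C)C)c(O[Si](C)(C)C(C)(C)C)c2)C=C1 | intermediate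
19 | 4-hydroxy-4-[(1E,5S)-7-[3,4-bis(tert-butyldimethylsilyloxy)phenyl]-5-(triethylsilyloxy)hept-1-en-1-yl]cyclohexa-2,5-dien-1-one | O=C1C=CC(O)(/C=C/CC[C@H](O[Si](CC)(CC)CC)CCc2ccc(O[Si](C)(C)C(C)(C)C)c(O[Si](C)(C)C(C)(C)C)c2)C=C1 | intermediate
20 | 4-hydroxy-4-[(1E,5S)-7-[3,4-bis(tert-butyldimethylsilyloxy)phenyl]-5-hydroxyhept-1-en-1-yl]cyclohexa-2,5-dien-1-one | O=C1C=CC(O)(/C=C/CC[C@H](O)CCc2ccc(O[Si](C)(C)C(C)(C)C)c(O[Si](C)(C)C(C)(C)C)c2)C=C1 | intermediate
21 | (3S,6E)-1-[3,4-bis(tert-butyldimethylsilyloxy)phenyl]-7-(1-hydroxy-4-oxocyclohexa-2,5-dien-1-yl)hept-6-en-3-yl acetate | CC(=O)O[C@@H](CC/C=C/C1(O)C=CC(=O)C=C1)CCc2ccc(O[Si](C)(C)C(C)(C)C)c(O[Si](C)(C)C(C)(C)C)c2 | intermediate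
22 | (3S,6E)-1-[3,4-bis(tert-butyldimethylsilyloxy)phenyl]-7-(4-hydroxyphenyl)hept-6-en-3-yl acetate | CC(=O)O[C@@H](CC/C=C/c1ccc(O)cc1)CCc1ccc(O[Si](C)(C)C(C)(C)C)c(O[Si](C)(C)C(C)(C)C)c1 | intermediate
23 | (3S,6E)-1-(3,4-dihydroxyphenyl)-7-(4-hydroxyphenyl)hept-6-en-3-yl acetate | CC(=O)O[C@@H](CC/C=C/c1ccc(O)cc1)CCc1ccc(O)c(O)c1 | target

**Step count**

Total: 14 steps. Longest linear sequence: 13 steps (steps 1–8 and 10–14); step 9 is a one-step side branch.

**Steps most likely to fail, with fallbacks**

1. Step 10. Dehydroiodination of the vinyl iodide by t-BuLi, or electron transfer and conjugate addition in place of 1,2-addition to the dienone, could erode the yield of the adduct. The fallback gives up the dienone addition and joins C7 to an aromatic ring B by cross-coupling.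
It sets out from alkyne 12. Hydrozirconation as in step 8 gives 13, which is not iodinated but treated with ZnCl2, Pd(PPh3)4 (5 mol %, zerovalent palladium) and commercial tert-butyl(4-iodophenoxy)dimethylsilane in THF at rt. This Negishi coupling should give the (E)-styrene carrying a TES ether at C3 and three aryl TBS ethers, F1. PPTS in MeOH/CH2Cl2 at 0 °C should remove only the TES group to give the C3 alcohol F2. Ac2O, pyridine and DMAP should convert it into the C3 acetate tris(TBS) ether F3. KHF2 in MeOH, as in step 14, should then release all three phenols, and the fallback rejoins the route at target 23.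

2. Step 11. Acid-induced ionisation or allylic transposition at the tertiary bis-allylic carbinol, or partial loss of aryl TBS groups, could compete with TES hydrolysis. The fallback separates the tasks and moves the acetate adjustment to the end.
It sets out from 18. Wet silica gel with aqueous oxalic acid in CH2Cl2 at rt should hydrolyse only the ketal, giving 19, now isolated. Zn dust in AcOH/THF should then give the ring B phenol that still carries the C3 TES ether and the ring A TBS ethers, F4. HF·pyridine in THF/pyridine should remove all silyl groups to give the tetraol F5. Ac2O, pyridine and DMAP should give the tetraacetate F6. NH4OAc in aqueous MeOH at rt, which cleaves aryl acetates much faster than alkyl acetates, should remove the three phenolic acetates, and the fallback rejoins the route at target 23.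

3. Step 4. Wurtz homocoupling during formation of the electron-rich benzylic Grignard reagent, or sluggish copper-catalysed opening, could starve the route of material. The fallback avoids a benzylic organometallic and sets C3 by kinetic resolution.
It sets out from chloride 4. Coupling with commercial allylmagnesium bromide in THF at 0 °C → rt should give 4-(but-3-en-1-yl)-1,2-bis(TBSO)benzene F7. mCPBA with NaHCO3 in CH2Cl2 should give the racemic epoxide F8. Hydrolytic kinetic resolution follows, with (R,R)-(salen)Co(OAc) (0.5 mol %, trivalent cobalt; salen = N,N'-bis(3,5-di-tert-butylsalicylidene)cyclohexane-1,2-diamine dianion) and 0.55 equiv H2O in THF. This should hydrolyse the (S)-epoxide and leave the (R)-epoxide, so the fallback rejoins the route at compound 8. The sense of the resolution is assigned from recalled precedent for 2-alkyloxiranes and should be confirmed on the first batch.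

**Further compounds**

F1 | step 10 | {[(3S,6E)-1-[3,4-bis(tert-butyldimethylsilyloxy)phenyl]-7-[4-(tert-butyldimethylsilyloxy)phenyl]hept-6-en-3-yl]oxy}triethylsilane | CC[Si](CC)(CC)O[C@@H](CC/C=C/c1ccc(O[Si](C)(C)C(C)(C)C)cc1)CCc1ccc(O[Si](C)(C)C(C)(C)C)c(O[Si](C)(C)C(C)(C)C)c1
F2 | step 10 | (3S,6E)-1-[3,4-bis(tert-butyldimethylsilyloxy)phenyl]-7-[4-(tert-butyldimethylsilyloxy)phenyl]hept-6-en-3-ol | O[C@@H](CC/C=C/c1ccc(O[Si](C)(C)C(C)(C)C)cc1)CCc1ccc(O[Si](C)(C)C(C)(C)C)c(O[Si](C)(C)C(C)(C)C)c1
F3 | step 10 | (3S,6E)-1-[3,4-bis(tert-butyldimethylsilyloxy)phenyl]-7-[4-(tert-butyldimethylsilyloxy)phenyl]hept-6-en-3-yl acetate | CC(=O)O[C@@H](CC/C=C/c1ccc(O[Si](C)(C)C(C)(C)C)cc1)CCc1ccc(O[Si](C)(C)C(C)(C)C)c(O[Si](C)(C)C(C)(C)C)c1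
F4 | step 11 | 4-[(1E,5S)-7-[3,4-bis(tert-butyldimethylsilyloxy)phenyl]-5-(triethylsilyloxy)hept-1-en-1-yl]phenol | CC[Si](CC)(CC)O[C@@H](CC/C=C/c1ccc(O)cc1)CCc1ccc(O[Si](C)(C)C(C)(C)C)c(O[Si](C)(C)C(C)(C)C)c1
F5 | step 11 | 4-[(3S,6E)-3-hydroxy-7-(4-hydroxyphenyl)hept-6-en-1-yl]benzene-1,2-diol | O[C@@H](CC/C=C/c1ccc(O)cc1)CCc1ccc(O)c(O)c1
F6 | step 11 | (3S,6E)-7-(4-acetoxyphenyl)-1-(3,4-diacetoxyphenyl)hept-6-en-3-yl acetate | CC(=O)O[C@@H](CC/C=C/c1ccc(OC(C)=O)cc1)CCc1ccc(OC(C)=O)c(OC(C)=O)c1
F7 | step 4 | 4-(but-3-en-1-yl)-1,2-bis(tert-butyldimethylsilyloxy)benzene | C=CCCc1ccc(O[Si](C)(C)C(C)(C)C)c(O[Si](C)(C)C(C)(C)C)c1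
F8 | step 4 | racemic 2-{2-[3,4-bis(tert-butyldimethylsilyloxy)phenyl]ethyl}oxirane | C1OC1CCc1ccc(O[Si](C)(C)C(C)(C)C)c(O[Si](C)(C)C(C)(C)C)c1
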